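# Route to (2R,3R)-2-(2,3-dihydroxy-4-methoxyphenyl)-5,6-dihydroxy-3,7-dimethoxychroman-4-one by reductive pinacol closure of ring C

## Analysis of the target

The target is a 2,3-dihydroflavonol 3-methyl ether. Ring A is a benzene ring fused to ring C, a dihydropyran-4-one, and ring B is an aryl group on C2. Ring A is substituted at every position but C8: O1 at C8a, a methoxy group at C7, free hydroxyls at C5 and C6, and the C4 carbonyl at C4a. Ring B carries hydroxyls at C2' and C3' and a methoxy group at C4'. The only stereocentres are C2 (R) and C3 (R); they are trans, with the aryl group and the methoxy group both equatorial, which is the more stable arrangement. The sensitive features are the two catechol units, which oxidise in air, and the β-aryloxy ketone, which can open at O1–C2 under base and so lose the C2 configuration. C3–H is also enolisable. The synthesis is hard because seven oxygen substituents must be told apart (three methyl ethers against four free hydroxyls), because ring A is almost fully substituted, and because the trans C2/C3 pair is needed as one enantiomer. The strategy rests on C3 (bearing OMe) and C4 (the carbonyl) of ring C: they are neighbouring oxygen-bearing carbons, so each can be traced back to an aldehyde carbon and the C3–C4 bond to a reductive coupling of two carbonyl groups of like polarity.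

## Retrosynthetic reasoning

The four free phenols are unmasked last, because the catechols of 21 are air-sensitive. In the protected flavanone 20 the ring A catechol is a diphenylmethylene ketal and the ring B catechol a bis(benzyl) ether, so one hydrogenolysis removes all three groups and leaves the three methyl ethers.

The C3 methyl ether of 20 is traced to the C3 hydroxyl of ketol 19, and the C4 ketone of 19 to a benzylic carbinol. This turns C3 and C4 into a vicinal diol, the cis-diol 18, at the price of two adjustments after the ring closure. The C4 hydroxyl of 18 is benzylic to the very electron-rich ring A, which is what allows it to be oxidised in the presence of the C3 hydroxyl.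

The C3–C4 bond of 18 is cut to give dialdehyde 17. This bond is chosen because both of its carbons bear oxygen, so a pinacol coupling is its direct retron, and because the cut leaves C2 as the only stereocentre of the precursor. The forward step must close ring C, set C3 trans to the C2 aryl group and must not disturb C2. A cut at O1–C2 (a chalcone-type closure) would require the two centres to be made independently, and a cut at C4–C4a would raise a regiochemical question on ring A.

The α-aryloxy aldehyde of 17 is not configurationally robust, so both aldehydes are generated together at the last moment from diol 16. Diol 16 comes from diester 15, in which C2 is held as a much less labile α-aryloxy ester.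

Diester 15 is cut at O1–C2 into the ring A phenol 7 and the ring B aryl diazoacetate 14. This is the only bond that joins the two halves, so the disconnection is fully convergent, and an enantioselective carbene O–H insertion creates the C2 stereocentre in the same step. Phenol 7 carries the future C4 carbon as a methyl ester, which is inert towards the carbene.

Diazo ester 14 comes by diazo transfer from arylacetate 13. Ester 13 is the one-carbon homologue of aldehyde 9, reached through nitrile 11, and 9 is the bis(benzyl) ether of commercial aldehyde 8, which already has the ring B oxygen pattern.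

Phenol 7 needs three kinds of oxygen on one ring. The diphenylmethylene ketal solves this: in triol 6 only the adjacent C2 and C3 hydroxyls can form it, so the C6 hydroxyl (the future O1) stays free without any selective alkylation. Triol 6 is traced to aldehyde 4 by a Dakin oxidation, 4 to the symmetrical resorcinol ester 2 by formylation, and 2 to commercial ester 1 by methylation of its most acidic hydroxyl.

## Alternatives that were turned down

Alternative 1: The C2–C3 bond and the C3–O bond of the methyl ether are cut together, so that C3 is a carbene carbon. In the forward step Rh2(OAc)4 would turn the ring A diazoketone A2 into a carbene, methanol A3 would add to it, and the resulting enol would be trapped by aldehyde 9 under a chiral phosphoric acid to give the acyclic aldol A1.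
- For it: three simple pieces meet in one step, the C3 methyl ether is present from the start, and no epimerisable α-aryloxy aldehyde occurs. On convergence and on the handling of the C3 oxygen it is stronger than the chosen route.
- Against it: ring C is not closed. Closing it means that the ring A phenol, once its methoxymethyl group is removed, must replace the benzylic hydroxyl of A1. A Mitsunobu closure inverts that centre and leads from A1 to the 2,3-cis series; an ionising closure through the ring B-stabilised cation discards the configuration the catalyst set. One of the two catalyst-controlled centres is therefore not used.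
- Against it: aldehyde 9 is electron-rich and ortho-substituted, hence a weak electrophile, so a simple 1,2-proton shift of the enol should compete with the aldol trapping.
- Comparison: three steps would still follow the key step (phenol release, cyclisation, hydrogenolysis), the same number as in the chosen route. The chosen route closes the ring and sets the C2/C3 relationship in one operation from a single preset centre.

Alternative 2: The C2–C3 bond is cut as a carbene C–H insertion. Diazoketone A5, in which O1 already carries the ring B benzyl group, would be treated with a chiral dirhodium tetracarboxylate such as Rh2(PTTL)4, in the enantiomer that gives the 2S ketone; the carbene at C3 inserts into one of the two enantiotopic benzylic C2–H bonds and closes ring C to flavanone A4.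
- For it: the precursor is assembled very quickly by a benzylation, C2 is set by the catalyst, and the ring and a stereocentre form together. In the number of steps to the ring system it is at least as strong as the chosen route.
- Against it: A4 has a methylene group at C3. The oxygen must be introduced later through an enolate or silyl enol ether, and a flavanone enolate can open at O1–C2 and racemise C2. A methylation follows.
- Against it: A4 carries a methyl ether at C5 that must be cleaved at the end in the presence of three others. At least four steps follow the key step.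
- Against it: the ether oxygen can attack the carbene to form an oxonium ylide and shift the benzyl group, the carbene can add to the electron-rich ring B, and insertion to a six-membered ring is less favoured than to a five-membered one.
- Comparison: the chosen route brings the C3 oxygen in with the carbon skeleton and needs only an oxidation-level adjustment at C4.

Alternative 3: Two bonds to ring A are cut, O1–C8a and C4–C4a, so that ring A enters as an aryne. CsF would release the aryne from silyl triflate A7, the hydroxyl oxygen of ester A8 would add at C8a, and the aryl anion at C4a would attack the ester to close ring C and give A6, the tetrabenzyl ether of the target.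
- For it: this is the most convergent plan. Both stereocentres are made in the acyclic ester A8, the C2 oxygen is retained, and A6 is one hydrogenolysis from the target. On end-game length it is clearly stronger (one step against three), and no redox adjustment is needed. The benzyloxy group next to C4a should also direct the nucleophile to the distal aryne carbon C8a, which is the required sense.
- Against it: A7 is a fully substituted ortho-silyl aryl triflate that needs several steps beyond a ring A phenol, and A8 needs an anti-selective, enantioselective glycolate aldol.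
- Against it: under fluoride the alkoxide of A8 can fragment by retro-aldol, or the aryl anion can be protonated by the hydroxyl before it reaches the ester. A hindered secondary benzylic alkoxide is also a poor partner for an aryne.
- Comparison: in the chosen route the two halves are joined covalently before the C–C bond is made, so regiochemistry is not in question, and every bond is formed under mild, non-basic conditions.

Key step: step 12

Assumption 1: the ring A catechol is carried as a diphenylmethylene ketal and the ring B catechol as a bis(benzyl) ether; all three groups are expected to fall in the final hydrogenolysis.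

Assumption 2: the sense of induction in step 9 is fixed by the choice of ligand antipode; the antipode that delivers the R ester 15 is used.

## Steps

Step 1
Reactants: 1 methyl 2,4,6-trihydroxybenzoate
Product: 2 methyl 2,6-dihydroxy-4-methoxybenzoate
Conditions: Me2SO4 (1.0 equiv), K2CO3 (1.0 equiv), acetone, rt
Reagents that add atoms: dimethyl sulfate COS(=O)(=O)OC
Why: Williamson O-methylation; the C4 hydroxyl is para to the ester, the most acidic, and the only one not hydrogen-bonded to the ester carbonyl, so one equivalent of base and methylating agent should alkylate it selectively.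

Step 2
Reactants: 2 methyl 2,6-dihydroxy-4-methoxybenzoate
Product: 4 methyl 3-formyl-2,6-dihydroxy-4-methoxybenzoate, via aryl iminium chloride 3 (not isolated)
Conditions: POCl3, DMF, MeCN, 0 °C to rt; then H2O, 50 °C
Reagents that add atoms: N,N-dimethylformamide CN(C)C=O; water O
Why: Vilsmeier–Haack formylation; C3 and C5 are equivalent by symmetry and each is ortho or para to three oxygen donors, and the first formyl group deactivates the ring against a second.

Step 3
Reactants: 4 methyl 3-formyl-2,6-dihydroxy-4-methoxybenzoate
Product: 6 methyl 2,3,6-trihydroxy-4-methoxybenzoate, via aryl formate 5 (not isolated)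
Conditions: 30% H2O2, H3BO3, H2SO4 (cat.), THF, rt, under N2
Reagents that add atoms: hydrogen peroxide OO
Why: Dakin oxidation; aryl migration is favoured by the hydroxyls ortho and para to the formyl group, the formate hydrolyses in the flask, and the acidic borate-buffered variant protects the electron-rich triol, which is carried on crude, from further oxidation.

Step 4
Reactants: 6 methyl 2,3,6-trihydroxy-4-methoxybenzoate
Product: 7 methyl 6-hydroxy-4-methoxy-2,3-[(diphenylmethylene)dioxy]benzoate
Conditions: Ph2CCl2 (1.3 equiv), Ph2O, 170 °C, N2 stream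
Reagents that add atoms: dichlorodiphenylmethane ClC(Cl)(c1ccccc1)c1ccccc1
Why: Ketalisation of a catechol; only the adjacent C2 and C3 hydroxyls can close the five-membered dioxole, so the C6 hydroxyl (the future O1) stays free without any selective alkylation.

Step 5
Reactants: 8 2,3-dihydroxy-4-methoxybenzaldehyde
Product: 9 2,3-bis(benzyloxy)-4-methoxybenzaldehyde
Conditions: BnBr (2.4 equiv), K2CO3, DMF, 60 °C
Reagents that add atoms: benzyl bromide BrCc1ccccc1
Why: Williamson ether synthesis; warm DMF is used so that the hydrogen-bonded C2 hydroxyl is alkylated as well.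

Step 6
Reactants: 9 2,3-bis(benzyloxy)-4-methoxybenzaldehyde
Product: 11 2-[2,3-bis(benzyloxy)-4-methoxyphenyl]acetonitrile, via N-(1-tosylvinyl)formamide 10 (not isolated)
Conditions: TosMIC (1.2 equiv), t-BuOK (2.4 equiv), DME, −35 °C; then MeOH, reflux
Reagents that add atoms: p-toluenesulfonylmethyl isocyanide [C-]#[N+]CS(=O)(=O)c1ccc(C)cc1
Why: Van Leusen reductive cyanation; the TosMIC anion adds to the aldehyde, the oxazoline opens to the vinyl formamide, and methanolysis with loss of sulfinate gives the homologous nitrile in one operation under conditions that benzyl ethers tolerate.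

Step 7
Reactants: 11 2-[2,3-bis(benzyloxy)-4-methoxyphenyl]acetonitrile
Product: 13 methyl 2-[2,3-bis(benzyloxy)-4-methoxyphenyl]acetate, via imidate hydrochloride 12 (not isolated)
Conditions: HCl (4 M in dioxane), MeOH, 0 °C to rt; then H2O
Reagents that add atoms: methanol CO; water O
Why: Pinner reaction; methanol adds to the protonated nitrile and the imidate salt is hydrolysed to the methyl ester, while aryl benzyl ethers are stable to anhydrous HCl at room temperature.

Step 8
Reactants: 13 methyl 2-[2,3-bis(benzyloxy)-4-methoxyphenyl]acetate
Product: 14 methyl 2-[2,3-bis(benzyloxy)-4-methoxyphenyl]-2-diazoacetate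
Conditions: 4-acetamidobenzenesulfonyl azide (1.3 equiv), DBU (1.5 equiv), MeCN, 0 °C to rt
Reagents that add atoms: 4-acetamidobenzenesulfonyl azide CC(=O)Nc1ccc(cc1)S(=O)(=O)N=[N+]=[N-]
Why: Regitz diazo transfer to the benzylic, ester-activated methylene group, the standard access to aryl diazoacetates.

Step 9
Reactants: 7 methyl 6-hydroxy-4-methoxy-2,3-[(diphenylmethylene)dioxy]benzoate; 14 methyl 2-[2,3-bis(benzyloxy)-4-methoxyphenyl]-2-diazoacetate
Product: 15 methyl 6-{(1R)-1-[2,3-bis(benzyloxy)-4-methoxyphenyl]-2-methoxy-2-oxoethoxy}-4-methoxy-2,3-[(diphenylmethylene)dioxy]benzoate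
Conditions: PdCl2(PhCN)2 (5 mol %), chiral spiro bisoxazoline ligand (6 mol %), NaB[3,5-(CF3)2C6H3]4 (12 mol %), 5 Å MS, CHCl3, 25–40 °C, slow addition of 14
Reagents that add atoms: none
Why: Enantioselective carbene O–H insertion of an α-aryl-α-diazoacetate into a phenol; the phenol oxygen attacks the palladium carbene and the proton is delivered to one face of the resulting enolate within the chiral ligand sphere, which sets C2, and the ester of 7 is inert to the carbene where a free aldehyde would not be.

Step 10
Reactants: 15 methyl 6-{(1R)-1-[2,3-bis(benzyloxy)-4-methoxyphenyl]-2-methoxy-2-oxoethoxy}-4-methoxy-2,3-[(diphenylmethylene)dioxy]benzoate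
Product: 16 (2R)-2-[2,3-bis(benzyloxy)-4-methoxyphenyl]-2-{2-(hydroxymethyl)-5-methoxy-3,4-[(diphenylmethylene)dioxy]phenoxy}ethan-1-ol
Conditions: LiAlH4 (2.5 equiv), THF, 0 °C to rt
Reagents that add atoms: none
Why: Hydride reduction of both esters; addition to the α-aryloxy ester is much faster than its enolisation, so C2 should be retained, and ethers and the ketal are inert.

Step 11
Reactants: 16 (2R)-2-[2,3-bis(benzyloxy)-4-methoxyphenyl]-2-{2-(hydroxymethyl)-5-methoxy-3,4-[(diphenylmethylene)dioxy]phenoxy}ethan-1-ol
Product: 17 6-{(1R)-1-[2,3-bis(benzyloxy)-4-methoxyphenyl]-2-oxoethoxy}-4-methoxy-2,3-[(diphenylmethylene)dioxy]benzaldehyde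
Conditions: Dess–Martin periodinane (3 equiv), NaHCO3, CH2Cl2, 0 °C to rt; rapid filtration through silica, used at once
Reagents that add atoms: none
Why: Dess–Martin oxidation of both primary alcohols; the buffered, non-basic conditions are the usual choice for aldehydes with an enolisable α-stereocentre, and 17 is not stored.

Step 12
Reactants: 17 6-{(1R)-1-[2,3-bis(benzyloxy)-4-methoxyphenyl]-2-oxoethoxy}-4-methoxy-2,3-[(diphenylmethylene)dioxy]benzaldehyde
Product: 18 (2R,3S,4S)-2-[2,3-bis(benzyloxy)-4-methoxyphenyl]-7-methoxy-5,6-[(diphenylmethylene)dioxy]chromane-3,4-diol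
Conditions: SmI2 (2.5 equiv, 0.1 M in THF), t-BuOH (2 equiv), THF, −78 °C, slow addition of 17 at high dilution; then sat. aq NaHCO3
Reagents that add atoms: none
Why: SmI2 (divalent samarium) gives a ketyl at one of the two aldehydes, most likely the conjugated ring A aldehyde; the ketyl carbon adds to the carbonyl carbon of the second, samarium-bound aldehyde and a second electron gives a trivalent samarium diolate that is protonated. The closest known reaction type is the SmI2 pinacol cyclisation of 1,6-dialdehydes to cis-cyclohexane-1,2-diols, which includes α-alkoxy dialdehydes. Ring C closes in the 6-exo-trig mode, with both carbonyl oxygens ending outside the new ring. C4 is controlled by the samarium ion, which bridges the two oxygens in the cyclic transition state and holds them cis. C3 is controlled by the existing C2 centre: in the half-chair the ring B aryl group sits pseudo-equatorial and the C3 oxygen takes the equatorial site trans to it, while the C4 oxygen goes pseudo-axial, away from the peri oxygen at C5. The step needs cyclisation to outrun two-electron reduction of the C3 carbonyl, which would expel the ring A phenoxide from C2; the 1,6 relation of the carbonyls, chelation, the low temperature and the absence of HMPA favour coupling. No base is present, so the enolisable C2 centre of 17 should be carried over unchanged.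

Step 13
Reactants: 18 (2R,3S,4S)-2-[2,3-bis(benzyloxy)-4-methoxyphenyl]-7-methoxy-5,6-[(diphenylmethylene)dioxy]chromane-3,4-diol
Product: 19 (2R,3R)-2-[2,3-bis(benzyloxy)-4-methoxyphenyl]-3-hydroxy-7-methoxy-5,6-[(diphenylmethylene)dioxy]chroman-4-one
Conditions: DDQ (1.3 equiv), CH2Cl2, pH 7 buffer, 0 °C to rt
Reagents that add atoms: none
Why: DDQ oxidation of an electron-rich benzylic alcohol by hydride abstraction; C4 is ortho or para to three ring A oxygens whereas the C3 carbinol is not benzylic, and the ketal has no benzylic hydrogen and aryl benzyl ethers react only slowly with DDQ at this temperature.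

Step 14
Reactants: 19 (2R,3R)-2-[2,3-bis(benzyloxy)-4-methoxyphenyl]-3-hydroxy-7-methoxy-5,6-[(diphenylmethylene)dioxy]chroman-4-one
Product: 20 (2R,3R)-2-[2,3-bis(benzyloxy)-4-methoxyphenyl]-3,7-dimethoxy-5,6-[(diphenylmethylene)dioxy]chroman-4-one
Conditions: MeI (excess), Ag2O (3 equiv), 4 Å MS, CH2Cl2, rt, dark
Reagents that add atoms: methyl iodide CI
Why: Purdie methylation; silver-assisted alkylation of the C3 hydroxyl proceeds without forming an enolate, which avoids epimerisation at C3 and opening of ring C at O1–C2.

Step 15
Reactants: 20 (2R,3R)-2-[2,3-bis(benzyloxy)-4-methoxyphenyl]-3,7-dimethoxy-5,6-[(diphenylmethylene)dioxy]chroman-4-one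
Product: 21 (2R,3R)-2-(2,3-dihydroxy-4-methoxyphenyl)-5,6-dihydroxy-3,7-dimethoxychroman-4-one
Conditions: H2 (1 atm), 10% Pd/C, THF–MeOH, rt; filtration and concentration under argon
Reagents that add atoms: none
Why: Hydrogenolysis of the two benzyl ethers and of the diphenylmethylene ketal; the C4 ketone is deactivated by the ring A oxygen donors and should survive, the methyl ethers are inert, and the air-sensitive product is handled under inert gas.

## Compound list

1 | methyl 2,4,6-trihydroxybenzoate | COC(=O)c1c(O)cc(O)cc1O | starting material
2 | methyl 2,6-dihydroxy-4-methoxybenzoate | COC(=O)c1c(O)cc(OC)cc1O | intermediate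
3 | [2,4-dihydroxy-6-methoxy-3-(methoxycarbonyl)benzylidene]dimethylammonium chloride | COC(=O)c1c(O)cc(OC)c(C=[N+](C)C)c1O.[Cl-] | intermediate
4 | methyl 3-formyl-2,6-dihydroxy-4-methoxybenzoate | COC(=O)c1c(O)cc(OC)c(C=O)c1O | intermediate
5 | methyl 3-(formyloxy)-2,6-dihydroxy-4-methoxybenzoate | COC(=O)c1c(O)cc(OC)c(OC=O)c1O | intermediate
6 | methyl 2,3,6-trihydroxy-4-methoxybenzoate | COC(=O)c1c(O)cc(OC)c(O)c1O | intermediate
7 | methyl 6-hydroxy-4-methoxy-2,3-[(diphenylmethylene)dioxy]benzoate (methyl 5-hydroxy-7-methoxy-2,2-diphenyl-1,3-benzodioxole-4-carboxylate) | COC(=O)c1c(O)cc(OC)c2OC(c3ccccc3)(c3ccccc3)Oc12 | intermediate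
8 | 2,3-dihydroxy-4-methoxybenzaldehyde | COc1ccc(C=O)c(O)c1O | starting material
9 | 2,3-bis(benzyloxy)-4-methoxybenzaldehyde | COc1ccc(C=O)c(OCc2ccccc2)c1OCc1ccccc1 | intermediate
10 | N-{2-[2,3-bis(benzyloxy)-4-methoxyphenyl]-1-(4-methylbenzenesulfonyl)ethenyl}formamide | O=CNC(=Cc1ccc(OC)c(OCc2ccccc2)c1OCc1ccccc1)S(=O)(=O)c1ccc(C)cc1 | intermediate
11 | 2-[2,3-bis(benzyloxy)-4-methoxyphenyl]acetonitrile | N#CCc1ccc(OC)c(OCc2ccccc2)c1OCc1ccccc1 | intermediate
12 | methyl 2-[2,3-bis(benzyloxy)-4-methoxyphenyl]ethanimidate hydrochloride | COC(=[NH2+])Cc1ccc(OC)c(OCc2ccccc2)c1OCc1ccccc1.[Cl-] | intermediate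
13 | methyl 2-[2,3-bis(benzyloxy)-4-methoxyphenyl]acetate | COC(=O)Cc1ccc(OC)c(OCc2ccccc2)c1OCc1ccccc1 | intermediate
14 | methyl 2-[2,3-bis(benzyloxy)-4-methoxyphenyl]-2-diazoacetate | COC(=O)C(=[N+]=[N-])c1ccc(OC)c(OCc2ccccc2)c1OCc1ccccc1 | intermediate
15 | methyl 6-{(1R)-1-[2,3-bis(benzyloxy)-4-methoxyphenyl]-2-methoxy-2-oxoethoxy}-4-methoxy-2,3-[(diphenylmethylene)dioxy]benzoate | COC(=O)c1c(O[C@@H](C(=O)OC)c2ccc(OC)c(OCc3ccccc3)c2OCc2ccccc2)cc(OC)c2OC(c3ccccc3)(c3ccccc3)Oc12 | intermediate
16 | (2R)-2-[2,3-bis(benzyloxy)-4-methoxyphenyl]-2-{2-(hydroxymethyl)-5-methoxy-3,4-[(diphenylmethylene)dioxy]phenoxy}ethan-1-ol | OCc1c(O[C@@H](CO)c2ccc(OC)c(OCc3ccccc3)c2OCc2ccccc2)cc(OC)c2OC(c3ccccc3)(c3ccccc3)Oc12 | intermediate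
17 | 6-{(1R)-1-[2,3-bis(benzyloxy)-4-methoxyphenyl]-2-oxoethoxy}-4-methoxy-2,3-[(diphenylmethylene)dioxy]benzaldehyde | O=Cc1c(O[C@@H](C=O)c2ccc(OC)c(OCc3ccccc3)c2OCc2ccccc2)cc(OC)c2OC(c3ccccc3)(c3ccccc3)Oc12 | intermediate
18 | (2R,3S,4S)-2-[2,3-bis(benzyloxy)-4-methoxyphenyl]-7-methoxy-5,6-[(diphenylmethylene)dioxy]chromane-3,4-diol (2,3-trans, 3,4-cis) | COc1ccc([C@H]2Oc3cc(OC)c4OC(c5ccccc5)(c5ccccc5)Oc4c3[C@H](O)[C@@H]2O)c(OCc2ccccc2)c1OCc1ccccc1 | intermediate
19 | (2R,3R)-2-[2,3-bis(benzyloxy)-4-methoxyphenyl]-3-hydroxy-7-methoxy-5,6-[(diphenylmethylene)dioxy]chroman-4-one | COc1ccc([C@H]2Oc3cc(OC)c4OC(c5ccccc5)(c5ccccc5)Oc4c3C(=O)[C@@H]2O)c(OCc2ccccc2)c1OCc1ccccc1 | intermediate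
20 | (2R,3R)-2-[2,3-bis(benzyloxy)-4-methoxyphenyl]-3,7-dimethoxy-5,6-[(diphenylmethylene)dioxy]chroman-4-one | COc1ccc([C@H]2Oc3cc(OC)c4OC(c5ccccc5)(c5ccccc5)Oc4c3C(=O)[C@@H]2OC)c(OCc2ccccc2)c1OCc1ccccc1 | intermediate
21 | (2R,3R)-2-(2,3-dihydroxy-4-methoxyphenyl)-5,6-dihydroxy-3,7-dimethoxychroman-4-one | COc1ccc([C@H]2Oc3cc(OC)c(O)c(O)c3C(=O)[C@@H]2OC)c(O)c1O | target

## Step count and least certain steps

Total step count: 15. Longest linear sequence: 11 steps (steps 5 to 15 from 8; the ring A branch, steps 1 to 4 followed by steps 9 to 15, is equally long).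

The key step, step 12, is the least certain. Two things are most likely to go wrong.
- Reductive cleavage of the C2–O1 bond: if the ketyl at C3 takes up a second electron before it couples, the ring A phenoxide is expelled from C2, a known course for α-oxygenated carbonyl compounds with SmI2.
- Erosion of the C2 configuration at the stage of the labile α-aryloxy aldehyde, which would appear as loss of enantiomeric purity because both new centres follow C2.

Poor control at C3 is a lesser concern. The fallback replaces the reductive coupling by olefin metathesis followed by dihydroxylation. It sets out from 17. Both aldehydes are methylenated under non-basic conditions with Cp2Ti(μ-Cl)(μ-CH2)AlMe2 (Tebbe reagent) in THF–toluene at −40 to 0 °C to give 4-ethenyl-5-{[(1S)-1-[2,3-bis(benzyloxy)-4-methoxyphenyl]prop-2-en-1-yl]oxy}-7-methoxy-2,2-diphenyl-1,3-benzodioxole F1. Ring-closing metathesis with (H2IMes)(PCy3)Cl2Ru=CHPh, the second-generation Grubbs catalyst, in CH2Cl2 at 40 °C should give (2S)-2-[2,3-bis(benzyloxy)-4-methoxyphenyl]-7-methoxy-5,6-[(diphenylmethylene)dioxy]-2H-chromene F2. Dihydroxylation with OsO4 (cat.) and N-methylmorpholine N-oxide in acetone–water should take place on the face opposite the C2 aryl group and give the 2,3-trans-3,4-cis diol, so that the sequence comes back to the route at 18. This fallback still passes through 17 and therefore answers the cleavage problem but not the configurational one.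

Step 9 is the next concern. The hydroxyl of 7 is hydrogen-bonded to the neighbouring ester and flanked by it, so slow insertion with competing carbene dimerisation is possible, and the facial selectivity of the proton transfer may be insufficient for this hindered pair. The fallback makes the C2–O bond by a stereospecific substitution and sets out from 14. Oxidation with dimethyldioxirane in acetone at −20 °C should give methyl 2-[2,3-bis(benzyloxy)-4-methoxyphenyl]-2-oxoacetate F3. Asymmetric transfer hydrogenation with RuCl(p-cymene)[(S,S)-TsDPEN] or its antipode, whichever gives the S alcohol, in HCO2H–Et3N should give methyl (2S)-2-[2,3-bis(benzyloxy)-4-methoxyphenyl]-2-hydroxyacetate F4. A Mitsunobu reaction of F4 with phenol 7 (PPh3, diisopropyl azodicarboxylate, toluene, 0 °C) should proceed with inversion, and the fallback comes back to the route at 15.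

In step 13 the oxidant may fail to discriminate. Hydride abstraction could occur at C2–H, which is benzylic to the electron-rich ring B and bound to O1, or the oxidation could be slow because the C4–H bond of the 3,4-cis diol lies close to the plane of ring A. The fallback differentiates the two hydroxyls by protection and sets out from 18. Silylation of the less hindered equatorial C3 hydroxyl (TBSCl, imidazole, DMF) should give (2R,3S,4S)-2-[2,3-bis(benzyloxy)-4-methoxyphenyl]-3-[(tert-butyldimethylsilyl)oxy]-7-methoxy-5,6-[(diphenylmethylene)dioxy]chroman-4-ol F5. Dess–Martin oxidation of the remaining C4 hydroxyl should give (2R,3R)-2-[2,3-bis(benzyloxy)-4-methoxyphenyl]-3-[(tert-butyldimethylsilyl)oxy]-7-methoxy-5,6-[(diphenylmethylene)dioxy]chroman-4-one F6, and desilylation with HF·pyridine in THF comes back to the route at 19.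

In step 14 the alkylation of a hindered hydroxyl that is hydrogen-bonded to the ketone may be sluggish. Long exposure could then allow epimerisation at C3, opening of ring C at O1–C2, or dehydrogenation towards the flavonol. The fallback installs the methyl ether before the ketone exists and sets out from 18. Heating with Bu2SnO in toluene with removal of water should give the 3,4-O-dibutylstannylene acetal of 18 F7. Treatment with MeI and CsF in DMF should alkylate the equatorial C3 oxygen and give (2R,3S,4S)-2-[2,3-bis(benzyloxy)-4-methoxyphenyl]-3,7-dimethoxy-5,6-[(diphenylmethylene)dioxy]chroman-4-ol F8. Dess–Martin oxidation of the C4 hydroxyl then comes back to the route at 20, so that 19 is bypassed.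

## Further compounds

F1 | step 12 | 4-ethenyl-5-{[(1S)-1-[2,3-bis(benzyloxy)-4-methoxyphenyl]prop-2-en-1-yl]oxy}-7-methoxy-2,2-diphenyl-1,3-benzodioxole | C=Cc1c(O[C@@H](C=C)c2ccc(OC)c(OCc3ccccc3)c2OCc2ccccc2)cc(OC)c2OC(c3ccccc3)(c3ccccc3)Oc12
F2 | step 12 | (2S)-2-[2,3-bis(benzyloxy)-4-methoxyphenyl]-7-methoxy-5,6-[(diphenylmethylene)dioxy]-2H-chromene | COc1ccc([C@H]2Oc3cc(OC)c4OC(c5ccccc5)(c5ccccc5)Oc4c3C=C2)c(OCc2ccccc2)c1OCc1ccccc1
F3 | step 9 | methyl 2-[2,3-bis(benzyloxy)-4-methoxyphenyl]-2-oxoacetate | COC(=O)C(=O)c1ccc(OC)c(OCc2ccccc2)c1OCc1ccccc1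
F4 | step 9 | methyl (2S)-2-[2,3-bis(benzyloxy)-4-methoxyphenyl]-2-hydroxyacetate | O[C@H](C(=O)OC)c1ccc(OC)c(OCc2ccccc2)c1OCc1ccccc1
F5 | step 13 | (2R,3S,4S)-2-[2,3-bis(benzyloxy)-4-methoxyphenyl]-3-[(tert-butyldimethylsilyl)oxy]-7-methoxy-5,6-[(diphenylmethylene)dioxy]chroman-4-ol | COc1ccc([C@H]2Oc3cc(OC)c4OC(c5ccccc5)(c5ccccc5)Oc4c3[C@H](O)[C@@H]2O[Si](C)(C)C(C)(C)C)c(OCc2ccccc2)c1OCc1ccccc1
F6 | step 13 | (2R,3R)-2-[2,3-bis(benzyloxy)-4-methoxyphenyl]-3-[(tert-butyldimethylsilyl)oxy]-7-methoxy-5,6-[(diphenylmethylene)dioxy]chroman-4-one | COc1ccc([C@H]2Oc3cc(OC)c4OC(c5ccccc5)(c5ccccc5)Oc4c3C(=O)[C@@H]2O[Si](C)(C)C(C)(C)C)c(OCc2ccccc2)c1OCc1ccccc1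
F7 | step 14 | 3,4-O-dibutylstannylene acetal of (2R,3S,4S)-2-[2,3-bis(benzyloxy)-4-methoxyphenyl]-7-methoxy-5,6-[(diphenylmethylene)dioxy]chromane-3,4-diol | COc1ccc([C@H]2Oc3cc(OC)c4OC(c5ccccc5)(c5ccccc5)Oc4c3[C@@H]3O[Sn](CCCC)(CCCC)O[C@H]23)c(OCc2ccccc2)c1OCc1ccccc1
F8 | step 14 | (2R,3S,4S)-2-[2,3-bis(benzyloxy)-4-methoxyphenyl]-3,7-dimethoxy-5,6-[(diphenylmethylene)dioxy]chroman-4-ol | COc1ccc([C@H]2Oc3cc(OC)c4OC(c5ccccc5)(c5ccccc5)Oc4c3[C@H](O)[C@@H]2OC)c(OCc2ccccc2)c1OCc1ccccc1
A1 | alternative 1 | (2R,3R)-1-[2,3-bis(benzyloxy)-4-methoxy-6-(methoxymethoxy)phenyl]-3-[2,3-bis(benzyloxy)-4-methoxyphenyl]-3-hydroxy-2-methoxypropan-1-one | COCOc1cc(OC)c(OCc2ccccc2)c(OCc2ccccc2)c1C(=O)[C@H](OC)[C@H](O)c1ccc(OC)c(OCc2ccccc2)c1OCc1ccccc1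
A2 | alternative 1 | 1-[2,3-bis(benzyloxy)-4-methoxy-6-(methoxymethoxy)phenyl]-2-diazoethan-1-one | COCOc1cc(OC)c(OCc2ccccc2)c(OCc2ccccc2)c1C(=O)C=[N+]=[N-]
A3 | alternative 1 | methanol | CO
A4 | alternative 2 | (2S)-6-(benzyloxy)-2-[2,3-bis(benzyloxy)-4-methoxyphenyl]-5,7-dimethoxychroman-4-one | COc1ccc([C@H]2Oc3cc(OC)c(OCc4ccccc4)c(OC)c3C(=O)C2)c(OCc2ccccc2)c1OCc1ccccc1
A5 | alternative 2 | 1-[3-(benzyloxy)-6-{[2,3-bis(benzyloxy)-4-methoxyphenyl]methoxy}-2,4-dimethoxyphenyl]-2-diazoethan-1-one | COc1ccc(COc2cc(OC)c(OCc3ccccc3)c(OC)c2C(=O)C=[N+]=[N-])c(OCc2ccccc2)c1OCc1ccccc1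
A6 | alternative 3 | (2R,3R)-5,6-bis(benzyloxy)-2-[2,3-bis(benzyloxy)-4-methoxyphenyl]-3,7-dimethoxychroman-4-one | COc1ccc([C@H]2Oc3cc(OC)c(OCc4ccccc4)c(OCc4ccccc4)c3C(=O)[C@@H]2OC)c(OCc2ccccc2)c1OCc1ccccc1
A7 | alternative 3 | 3,4-bis(benzyloxy)-5-methoxy-2-(trimethylsilyl)phenyl trifluoromethanesulfonate | COc1cc(OS(=O)(=O)C(F)(F)F)c([Si](C)(C)C)c(OCc2ccccc2)c1OCc1ccccc1
A8 | alternative 3 | methyl (2R,3R)-3-[2,3-bis(benzyloxy)-4-methoxyphenyl]-3-hydroxy-2-methoxypropanoate | COC(=O)[C@H](OC)[C@H](O)c1ccc(OC)c(OCc2ccccc2)c1OCc1ccccc1
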